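The readings come from a simulation for substances that don't exist, and the scatter is random.

Thursday's run charged 1.5 equiv of reagent, yet its starting material reads 13% after 8.00 min and 14% after 15.0 min. Sunday's run levels off near 67% product on 0.67 equiv of reagent, its limiting reagent.

| flask | starting material | reagent | free catalyst | remark |
|---|---|---|---|---|
| Sunday's | 0.092 M | 0.67 equiv | 2.3 mol% | run made earlier |
| Thursday's | 0.092 M | 1.5 equiv | 2.3 mol% | run made earlier |
| flask | 0.092 M | 1.00 equiv | 2.3 mol% |  |

| run | time / min | product / % | starting material / % |
|---|---|---|---|
| Sunday's | 1.00 | 26 | 72 |
| Sunday's | 2.00 | 45 | 55 |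
| Sunday's | 3.00 | 57 | 45 |
| Sunday's | 5.00 | 64 | 38 |
| Sunday's | 8.00 | 67 | 34 |
| Sunday's | 15.0 | 64 | 36 |
| Thursday's | 1.00 | 36 | 69 |
| Thursday's | 2.00 | 54 | 43 |
| Thursday's | 3.00 | 67 | 32 |
| Thursday's | 5.00 | 82 | 19 |
| Thursday's | 8.00 | 83 | 13 |
| Thursday's | 15.0 | 85 | 14 |

(scatter of a reading: 1.5 percentage points)

- apparent order in reagent when 30% of the starting material are converted (percent change of the rate of making product for one percent more reagent charged)
- apparent order in free catalyst when 30% of the starting material are converted (percent change of the rate of making product for one percent more free catalyst charged)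

- no earlier run changes the charge of free catalyst; that part of a forecast is a guess

What stopped Thursday's run? Its product reads 85% against 1.5 equiv of reagent, so reagent remained, and I read the stall as a dying catalyst.

How fast does it die? Take the logarithm of charge over starting material left: in Thursday's run it reaches 0.371 after 1.00 min and 1.97 at the end. If the catalyst fades exponentially, and you neglect the falling reagent, that gives 5.30 min, the catalyst life, the time in which working catalyst falls by a factor e.

What does that do to the orders? Your flask should pass 30% near 1.00 min, since the first product readings are 26% and 36%. One percent more catalyst arrives about one percent sooner, with more survivors, so I reckon the catalyst order as one plus arrival time over life, 1.19. This is inferred, since no run varies the catalyst. Those first readings give me a reagent order of 0.404.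

The forecast differs: 0.37 for reagent and 1 for catalyst, saying “I guess first order, with wide uncertainty”.

The flask gives 0.34 and 1.2.

    reagent + free catalyst → catalyst intermediate A (k = 15.8 M⁻¹ s⁻¹)
    starting material + catalyst intermediate A ⇌ catalyst intermediate B (K = 33.3 M⁻¹, k = 21.4 M⁻¹ s⁻¹)
    catalyst intermediate B ⇌ released group + catalyst intermediate C (K = 0.269 M, k = 0.736 s⁻¹)
    catalyst intermediate C → free catalyst + product (k = 1.93 s⁻¹)
    catalyst intermediate A → spent catalyst (k = 0.0116 s⁻¹)

Your flask reaches 30% conversion at 0.914 min, and that arrival time with the catalyst life gives a catalyst order of 1.17. At 6.00 min your flask holds 80.5% of its catalyst as spent catalyst, so 19.5% is unspent, less than the 32.2% that a life of 5.30 min gives, and at 12.0 min spent catalyst stands at 97.2% with 14% of the starting material left.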